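**Retrosynthetic overview**
1. Target ⇐ removal of two silyl ethers ⇐ tiglate installed by Mitsunobu inversion at C6 of a macrocyclic allylic alcohol.
2. Ten-membered ring (formed second; last C–C bond is C6–C7): a 3-(bromomethyl)butenolide becomes an allylchromium whose lactone β-carbon C7, normally an acceptor carbon, attacks the C6 enal carbon. C6 and C7 are set from C8.
3. Butenolide (formed first): ring-closing metathesis of the 2-(bromomethyl)acrylate of a C8 allylic alcohol. C8 comes from (S)-epichlorohydrin (alkenyl Grignard opening, then sulfonium-ylide homologation).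
4. Open chain with both trisubstituted alkenes: phosphonoacetate + acrolein (Michael), iodo-Wittig (C1=C10), Horner–Wadsworth–Emmons with glyoxal dimethyl acetal (C4=C5), reduction, silylation.

Assumption: the SMILES is taken as drawn, i.e. (6S,7R,8S) with the ring carbons cis across both ring alkenes (5E,9E in the systematic name because CH2OH outranks the ring CH2).
Atom labels C1–C15 follow germacrane numbering of the target (ring C1–C10; lactone C11–C13 with C12 the carbonyl; C14 on C10; C15 on C4). TBS = tert-butyldimethylsilyl.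

**Step 1**
Reactants: 1 triethyl phosphonoacetate; 2 acrolein
Product: 3 ethyl 2-(diethoxyphosphoryl)-5-oxopentanoate (racemic)
Conditions: NaOEt (10 mol %), EtOH, −10 °C, slow addition of 2
Reagents that add atoms: none
Why: Base-catalysed Michael addition of the phosphonoacetate carbanion to acrolein, with slow addition at low temperature to suppress double addition; the new stereocentre is racemic and is erased in step 3.

**Step 2**
Reactants: 3 ethyl 2-(diethoxyphosphoryl)-5-oxopentanoate; 4 ethyl (triphenylphosphoranylidene)acetate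
Product: 6 diethyl (2Z)-6-(diethoxyphosphoryl)-2-iodohept-2-enedioate, via iodo ylide 5 (not isolated)
Conditions: NIS (1.05 equiv), CH2Cl2, −20 °C, 20 min; then 3, −20 °C → rt
Reagents that add atoms: N-iodosuccinimide O=C1CCC(=O)N1I
Why: Wittig olefination with the stabilised α-iodo ylide made by iodination of 4 reacts only at the aldehyde and places the chain trans to the ester, so iodine is cis to the chain (2Z), which fixes the future C1=C10 geometry.

**Step 3**
Reactants: 6 diethyl (2Z)-6-(diethoxyphosphoryl)-2-iodohept-2-enedioate; 7 2,2-dimethoxyacetaldehyde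
Product: 8 ethyl (2Z,6E)-6-(ethoxycarbonyl)-2-iodo-8,8-dimethoxyocta-2,6-dienoate
Conditions: K2CO3, THF/H2O, rt (7 used as its 60% aqueous solution)
Reagents that add atoms: none
Why: Horner–Wadsworth–Emmons olefination of the α-substituted phosphonoacetate with an activated aldehyde gives mainly the enoate with the acetal carbon trans to the ester (6E), the geometry needed for C4=C5.

**Step 4**
Reactants: 8 ethyl (2Z,6E)-6-(ethoxycarbonyl)-2-iodo-8,8-dimethoxyocta-2,6-dienoate
Product: 9 (2Z,6E)-6-(hydroxymethyl)-2-iodo-8,8-dimethoxyocta-2,6-dien-1-ol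
Conditions: i-Bu2AlH (5 equiv), CH2Cl2, −78 °C; aq KNa tartrate
Reagents that add atoms: none
Why: i-Bu2AlH 1,2-reduction of both enoates to allylic alcohols at low temperature leaves the alkenyl iodide, the acetal and both alkene geometries untouched.

**Step 5**
Reactants: 9 (2Z,6E)-6-(hydroxymethyl)-2-iodo-8,8-dimethoxyocta-2,6-dien-1-ol
Product: 10 (2Z,6E)-1-(TBSO)-6-(TBSOCH2)-2-iodo-8,8-dimethoxyocta-2,6-diene
Conditions: TBSCl (2.4 equiv), imidazole, DMF, 0 °C → rt
Reagents that add atoms: tert-butyldimethylsilyl chloride CC(C)(C)[Si](C)(C)Cl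
Why: Standard silylation of the two primary allylic alcohols (the future C14 and C15 hydroxyls) masks them until the last step.

**Step 6**
Reactants: 10 (2Z,6E)-1-(TBSO)-6-(TBSOCH2)-2-iodo-8,8-dimethoxyocta-2,6-diene; 11 (S)-epichlorohydrin
Product: 13 (2S,4E,8E)-4,8-bis(TBSOCH2)-1-chloro-10,10-dimethoxydeca-4,8-dien-2-ol, via alkenylmagnesium chloride 12 (not isolated)
Conditions: i-PrMgCl·LiCl (1.1 equiv), THF, −15 → 0 °C; CuI (10 mol %), then 11, −30 → 0 °C; H2O
Reagents that add atoms: none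
Why: Iodine–magnesium exchange with retention of alkene geometry, then copper-catalysed SN2 opening of the epoxide at its CH2 terminus, forms C9–C10 and leaves the stereocentre of 11 untouched, so C8 is S.

**Step 7**
Reactants: 13 (2S,4E,8E)-4,8-bis(TBSOCH2)-1-chloro-10,10-dimethoxydeca-4,8-dien-2-ol
Product: 15 (3S,5E,9E)-5,9-bis(TBSOCH2)-11,11-dimethoxyundeca-1,5,9-trien-3-ol, via epoxide 14 (not isolated)
Conditions: Me3S+ I− (4 equiv), n-BuLi (3.9 equiv), THF, −10 °C → rt; H2O
Reagents that add atoms: trimethylsulfonium iodide C[S+](C)C.[I-]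
Why: The sulfonium ylide first closes the chlorohydrin to the terminal epoxide, then opens it at CH2 and eliminates Me2S (one-carbon homologation of an epoxide to an allylic alcohol), with the C8–O bond never broken (retention).

**Step 8**
Reactants: 15 (3S,5E,9E)-5,9-bis(TBSOCH2)-11,11-dimethoxyundeca-1,5,9-trien-3-ol; 16 2-(bromomethyl)acrylic acid
Product: 17 (3S,5E,9E)-5,9-bis(TBSOCH2)-11,11-dimethoxyundeca-1,5,9-trien-3-yl 2-(bromomethyl)prop-2-enoate
Conditions: DCC, DMAP (5 mol %), CH2Cl2, −20 → 0 °C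
Reagents that add atoms: none
Why: Steglich esterification of the secondary allylic alcohol, run cold with only catalytic DMAP to limit attack on the allylic bromide.

**Step 9**
Reactants: 17 (3S,5E,9E)-5,9-bis(TBSOCH2)-11,11-dimethoxyundeca-1,5,9-trien-3-yl 2-(bromomethyl)prop-2-enoate
Product: 18 (5S)-3-(bromomethyl)-5-[(2E,6E)-2,6-bis(TBSOCH2)-8,8-dimethoxyocta-2,6-dien-1-yl]furan-2(5H)-one
Conditions: second-generation Hoveyda–Grubbs catalyst, RuCl2(H2IMes)(=CH-C6H4-2-O-i-Pr) (10 mol %), toluene (5 mM), 80 °C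
Reagents that add atoms: none
Why: Ring-closing metathesis between the terminal vinyl group and the 1,1-disubstituted acrylate closes the butenolide (first ring) with loss of ethene, as for methacrylates of allylic alcohols; the trisubstituted chain alkenes are too hindered to engage.

**Step 10**
Reactants: 18 (5S)-3-(bromomethyl)-5-[(2E,6E)-2,6-bis(TBSOCH2)-8,8-dimethoxyocta-2,6-dien-1-yl]furan-2(5H)-one
Product: 19 (2E,6E)-8-[(2S)-4-(bromomethyl)-5-oxo-2,5-dihydrofuran-2-yl]-3,7-bis(TBSOCH2)octa-2,6-dienal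
Conditions: 10% aq oxalic acid on SiO2, CH2Cl2, rt
Reagents that add atoms: water O
Why: Mild acid hydrolysis of the allylic dimethyl acetal is far faster than silyl ether cleavage and unmasks the C6 enal without isomerising C4=C5.

**Step 11**
Reactants: 19 (2E,6E)-8-[(2S)-4-(bromomethyl)-5-oxo-2,5-dihydrofuran-2-yl]-3,7-bis(TBSOCH2)octa-2,6-dienal
Product: 21 (3aS,4R,5E,9E,11aS)-4-hydroxy-6,10-bis(TBSOCH2)-3-methylidene-3a,4,7,8,11,11a-hexahydrocyclodeca[b]furan-2(3H)-one, via allylchromium dichloride 20 (not isolated)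
Conditions: CrCl2 (10 equiv), THF, rt, slow addition of 19 (final 2 mM); H2O
Reagents that add atoms: none
Why: Proposed new method: CrCl2 inserts into the allylic C–Br bond to give an allylchromium in which the butenolide β-carbon C7, normally the electrophilic terminus, is nucleophilic (a lactone homoenolate equivalent) and adds to the C6 enal carbonyl through a chair six-membered transition state at high dilution, closing the ten-membered ring (closest known reactions: intermolecular Nozaki–Hiyama/Barbier 2-(alkoxycarbonyl)allylation of aldehydes with 3-(bromomethyl)furan-2(5H)-ones and macrocyclic Nozaki–Hiyama allylations); the tether on C8 can reach C7 only from the face anti to C9 (trans-fused lactone), and the fixed E-type allyl geometry with the enal substituent equatorial gives the anti adduct, i.e. 6R, the C6 epimer of the target.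

**Step 12**
Reactants: 21 (3aS,4R,5E,9E,11aS)-4-hydroxy-6,10-bis(TBSOCH2)-3-methylidene-3a,4,7,8,11,11a-hexahydrocyclodeca[b]furan-2(3H)-one; 22 tiglic acid
Product: 23 (3aR,4S,5E,9E,11aS)-6,10-bis(TBSOCH2)-3-methylidene-2-oxo-2,3,3a,4,7,8,11,11a-octahydrocyclodeca[b]furan-4-yl (2E)-2-methylbut-2-enoate
Conditions: PPh3/DIAD premixed, then 21 and 22, toluene, 0 °C → rt
Reagents that add atoms: none
Why: Mitsunobu esterification, in which tiglate displaces the alkoxyphosphonium by SN2, inverts C6 from R to S and installs the ester in one step, while SN2' is blocked because the distal alkene carbon C4 is fully substituted (the C3a descriptor changes from S to R only through CIP priorities).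

**Step 13**
Reactants: 23 (3aR,4S,5E,9E,11aS)-6,10-bis(TBSOCH2)-3-methylidene-2-oxo-2,3,3a,4,7,8,11,11a-octahydrocyclodeca[b]furan-4-yl (2E)-2-methylbut-2-enoate
Product: 24 (3aR,4S,5E,9E,11aS)-6,10-bis(hydroxymethyl)-3-methylidene-2-oxo-2,3,3a,4,7,8,11,11a-octahydrocyclodeca[b]furan-4-yl (2E)-2-methylbut-2-enoate (target)
Conditions: HF·pyridine, pyridine/THF, 0 °C → rt
Reagents that add atoms: none
Why: Buffered fluoride cleavage of the two primary allylic TBS ethers leaves the α-methylene lactone and the tiglate intact, and acyl migration is excluded because the C15 hydroxyl is trans to C6 across the alkene.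

**Compound list**
1 | triethyl phosphonoacetate | CCOC(=O)CP(=O)(OCC)OCC | starting material
2 | acrolein | C=CC=O | starting material
3 | ethyl 2-(diethoxyphosphoryl)-5-oxopentanoate (racemic) | CCOC(=O)C(CCC=O)P(=O)(OCC)OCC | intermediate
4 | ethyl (triphenylphosphoranylidene)acetate | CCOC(=O)C=P(c1ccccc1)(c1ccccc1)c1ccccc1 | starting material
5 | ethyl iodo(triphenylphosphoranylidene)acetate (iodo ylide) | CCOC(=O)C(I)=P(c1ccccc1)(c1ccccc1)c1ccccc1 | intermediate
6 | diethyl (2Z)-6-(diethoxyphosphoryl)-2-iodohept-2-enedioate (racemic) | CCOC(=O)/C(I)=C/CCC(C(=O)OCC)P(=O)(OCC)OCC | intermediate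
7 | 2,2-dimethoxyacetaldehyde | COC(OC)C=O | starting material
8 | ethyl (2Z,6E)-6-(ethoxycarbonyl)-2-iodo-8,8-dimethoxyocta-2,6-dienoate | CCOC(=O)/C(I)=C/CC/C(C(=O)OCC)=C\C(OC)OC | intermediate
9 | (2Z,6E)-6-(hydroxymethyl)-2-iodo-8,8-dimethoxyocta-2,6-dien-1-ol | OC/C(I)=C/CC/C(CO)=C\C(OC)OC | intermediate
10 | (2Z,6E)-1-(TBSO)-6-(TBSOCH2)-2-iodo-8,8-dimethoxyocta-2,6-diene | CC(C)(C)[Si](C)(C)OC/C(I)=C/CC/C(CO[Si](C)(C)C(C)(C)C)=C\C(OC)OC | intermediate
11 | (S)-epichlorohydrin | ClC[C@@H]1CO1 | starting material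
12 | alkenylmagnesium chloride (MgCl in place of I in 10, same geometry) | CC(C)(C)[Si](C)(C)OC/C([Mg]Cl)=C/CC/C(CO[Si](C)(C)C(C)(C)C)=C\C(OC)OC | intermediate
13 | (2S,4E,8E)-4,8-bis(TBSOCH2)-1-chloro-10,10-dimethoxydeca-4,8-dien-2-ol | ClC[C@@H](O)C/C(CO[Si](C)(C)C(C)(C)C)=C\CC/C(CO[Si](C)(C)C(C)(C)C)=C\C(OC)OC | intermediate
14 | (2S)-2-[(2E,6E)-2,6-bis(TBSOCH2)-8,8-dimethoxyocta-2,6-dien-1-yl]oxirane | C1O[C@H]1C/C(CO[Si](C)(C)C(C)(C)C)=C\CC/C(CO[Si](C)(C)C(C)(C)C)=C\C(OC)OC | intermediate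
15 | (3S,5E,9E)-5,9-bis(TBSOCH2)-11,11-dimethoxyundeca-1,5,9-trien-3-ol | C=C[C@@H](O)C/C(CO[Si](C)(C)C(C)(C)C)=C\CC/C(CO[Si](C)(C)C(C)(C)C)=C\C(OC)OC | intermediate
16 | 2-(bromomethyl)acrylic acid | C=C(CBr)C(=O)O | starting material
17 | (3S,5E,9E)-5,9-bis(TBSOCH2)-11,11-dimethoxyundeca-1,5,9-trien-3-yl 2-(bromomethyl)prop-2-enoate | C=C[C@@H](OC(=O)C(=C)CBr)C/C(CO[Si](C)(C)C(C)(C)C)=C\CC/C(CO[Si](C)(C)C(C)(C)C)=C\C(OC)OC | intermediate
18 | (5S)-3-(bromomethyl)-5-[(2E,6E)-2,6-bis(TBSOCH2)-8,8-dimethoxyocta-2,6-dien-1-yl]furan-2(5H)-one | BrCC1=C[C@@H](OC1=O)C/C(CO[Si](C)(C)C(C)(C)C)=C\CC/C(CO[Si](C)(C)C(C)(C)C)=C\C(OC)OC | intermediate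
19 | (2E,6E)-8-[(2S)-4-(bromomethyl)-5-oxo-2,5-dihydrofuran-2-yl]-3,7-bis(TBSOCH2)octa-2,6-dienal | BrCC1=C[C@@H](OC1=O)C/C(CO[Si](C)(C)C(C)(C)C)=C\CC/C(CO[Si](C)(C)C(C)(C)C)=C\C=O | intermediate
20 | allylchromium dichloride (CrCl2 in place of Br in 19; THF ligands omitted) | Cl[Cr](Cl)CC1=C[C@@H](OC1=O)C/C(CO[Si](C)(C)C(C)(C)C)=C\CC/C(CO[Si](C)(C)C(C)(C)C)=C\C=O | intermediate
21 | (3aS,4R,5E,9E,11aS)-4-hydroxy-6,10-bis(TBSOCH2)-3-methylidene-3a,4,7,8,11,11a-hexahydrocyclodeca[b]furan-2(3H)-one (6R alcohol, trans-fused lactone) | C=C1C(=O)O[C@H]2C/C(CO[Si](C)(C)C(C)(C)C)=C\CC/C(CO[Si](C)(C)C(C)(C)C)=C\[C@@H](O)[C@H]12 | intermediate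
22 | tiglic acid, (2E)-2-methylbut-2-enoic acid | C/C=C(\C)C(=O)O | starting material
23 | (3aR,4S,5E,9E,11aS)-6,10-bis(TBSOCH2)-3-methylidene-2-oxo-2,3,3a,4,7,8,11,11a-octahydrocyclodeca[b]furan-4-yl (2E)-2-methylbut-2-enoate | C=C1C(=O)O[C@H]2C/C(CO[Si](C)(C)C(C)(C)C)=C\CC/C(CO[Si](C)(C)C(C)(C)C)=C\[C@H](OC(=O)/C(C)=C/C)[C@H]12 | intermediate
24 | (3aR,4S,5E,9E,11aS)-6,10-bis(hydroxymethyl)-3-methylidene-2-oxo-2,3,3a,4,7,8,11,11a-octahydrocyclodeca[b]furan-4-yl (2E)-2-methylbut-2-enoate | C=C1C(=O)O[C@H]2C/C(CO)=C\CC/C(CO)=C\[C@H](OC(=O)/C(C)=C/C)[C@H]12 | target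

**Totals**
Total step count: 13. Longest linear sequence: 13.

**Steps most likely to fail, with fallbacks**

Step 11 (macrocyclising allylchromium addition): the risks are oligomerisation, reduction of the bromide, or the wrong ring fusion. The fallback sets out from 18 and comes back at 21. It replaces the reductive in-situ metalation by an isolable allylboron nucleophile. Borylation of the allylic bromide with bis(pinacolato)diboron and Pd2(dba)3 gives the allylboronate F4. Acetal hydrolysis as in step 10 gives the boryl enal F5. Intramolecular allylboration with catalytic Sc(OTf)3 at high dilution runs through the same chair transition state, and hydrolytic work-up gives 21.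

Step 12 (Mitsunobu inversion at the hindered C6 allylic alcohol): the risks are elimination or no reaction. The fallback sets out from 21 and comes back at 23. It inverts C6 by oxidation and reduction instead of substitution. Dess–Martin periodinane gives the C6 enone F6. Reduction with (S)-2-methyl-CBS-oxazaborolidine and catecholborane at −78 °C, with the alkenyl group as the large substituent, gives the 6S alcohol F7. Acylation with (E)-2-methylbut-2-enoyl chloride, pyridine and DMAP gives 23 with retention.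

Step 9 (metathesis onto the bromomethyl acrylate): the risk is a stalled ring closure or catalyst degradation by the allylic bromide. The fallback sets out from 13 and comes back at 18. It builds the butenolide by epoxide alkylation and elimination instead of metathesis. NaOH closes 13 to epoxide 14, which is isolated. Opening 14 at CH2 with the dianion of (phenylselanyl)acetic acid (LiN(i-Pr)2, THF) and lactonisation with TsOH gives the α-selanyl lactone F1. Deprotonation (LiN(i-Pr)2, −78 °C) and trapping with formaldehyde gives the hydroxymethyl selenide F2. Oxidation with H2O2 and selenoxide syn-elimination, which avoids the carbinol carbon and so goes into the ring, gives the 3-(hydroxymethyl)butenolide F3. CBr4/PPh3 converts F3 into 18.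

**Further compounds**
F1 | step 9 | (5S)-5-[(2E,6E)-2,6-bis(TBSOCH2)-8,8-dimethoxyocta-2,6-dien-1-yl]-3-(phenylselanyl)oxolan-2-one | c1ccccc1[Se]C1C[C@@H](OC1=O)C/C(CO[Si](C)(C)C(C)(C)C)=C\CC/C(CO[Si](C)(C)C(C)(C)C)=C\C(OC)OC
F2 | step 9 | (5S)-5-[(2E,6E)-2,6-bis(TBSOCH2)-8,8-dimethoxyocta-2,6-dien-1-yl]-3-(hydroxymethyl)-3-(phenylselanyl)oxolan-2-one | OCC1([Se]c2ccccc2)C[C@@H](OC1=O)C/C(CO[Si](C)(C)C(C)(C)C)=C\CC/C(CO[Si](C)(C)C(C)(C)C)=C\C(OC)OC
F3 | step 9 | (5S)-5-[(2E,6E)-2,6-bis(TBSOCH2)-8,8-dimethoxyocta-2,6-dien-1-yl]-3-(hydroxymethyl)furan-2(5H)-one | OCC1=C[C@@H](OC1=O)C/C(CO[Si](C)(C)C(C)(C)C)=C\CC/C(CO[Si](C)(C)C(C)(C)C)=C\C(OC)OC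
F4 | step 11 | (5S)-5-[(2E,6E)-2,6-bis(TBSOCH2)-8,8-dimethoxyocta-2,6-dien-1-yl]-3-[(4,4,5,5-tetramethyl-1,3,2-dioxaborolan-2-yl)methyl]furan-2(5H)-one | CC1(C)OB(CC2=C[C@@H](OC2=O)C/C(CO[Si](C)(C)C(C)(C)C)=C\CC/C(CO[Si](C)(C)C(C)(C)C)=C\C(OC)OC)OC1(C)C
F5 | step 11 | (2E,6E)-3,7-bis(TBSOCH2)-8-{(2S)-5-oxo-4-[(4,4,5,5-tetramethyl-1,3,2-dioxaborolan-2-yl)methyl]-2,5-dihydrofuran-2-yl}octa-2,6-dienal | CC1(C)OB(CC2=C[C@@H](OC2=O)C/C(CO[Si](C)(C)C(C)(C)C)=C\CC/C(CO[Si](C)(C)C(C)(C)C)=C\C=O)OC1(C)C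
F6 | step 12 | (3aR,5E,9E,11aS)-6,10-bis(TBSOCH2)-3-methylidene-7,8,11,11a-tetrahydrocyclodeca[b]furan-2,4(3H,3aH)-dione | C=C1C(=O)O[C@H]2C/C(CO[Si](C)(C)C(C)(C)C)=C\CC/C(CO[Si](C)(C)C(C)(C)C)=C\C(=O)[C@H]12
F7 | step 12 | (3aS,4S,5E,9E,11aS)-4-hydroxy-6,10-bis(TBSOCH2)-3-methylidene-3a,4,7,8,11,11a-hexahydrocyclodeca[b]furan-2(3H)-one | C=C1C(=O)O[C@H]2C/C(CO[Si](C)(C)C(C)(C)C)=C\CC/C(CO[Si](C)(C)C(C)(C)C)=C\[C@H](O)[C@H]12
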